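## Structural features

The target is a 2,3-dihydrobenzofuran in which benzene ring A (C3a, C4 to C7, C7a) is fused to dihydrofuran ring B (O1, C2, C3). C2 carries a 4-hydroxyphenyl group, C3 a 3,5-dihydroxyphenyl group, C4 a hydroxyl group, and C6 a 6-hydroxybenzofuran-2-yl unit joined through a biaryl bond. C2 and C3 are neighbouring stereocentres with their aryl groups trans, both S. All five oxygens outside the rings are free phenols on electron-rich rings, so the final compound is sensitive to oxidation, and the 2-arylbenzofuran is sensitive to electrophiles. The C2–O1 bond is benzylic and activated by the para oxygen of its aryl group, so it ionises easily and C2 can be epimerised towards the more stable trans arrangement. C3 is a diarylmethine with no acidifying or directing group, so its absolute configuration cannot be repaired later and must come from an asymmetric bond formation; this is the real difficulty. The key step uses two facts: C3 is bound to two aryl carbons (C3a of ring A and C1 of the resorcinol ring) and can therefore be a diaryl carbene carbon, and the C2–H bond lies 1,5 to it through C3a, C7a and O1 and is hydridic (benzylic, next to O1, para-oxygenated aryl).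

## Logic of the disconnections

**15 to 14.** The five aryl O–H groups are traced back to five O–CH3 bonds. Methyl ethers are the only masks that survive organomagnesium addition, hot hydrazine, a metal carbene, strong acid and palladium catalysis. Every earlier intermediate becomes non-acidic and stable to air. The forward demand is one Lewis-acid ether cleavage at the end that leaves the C2–O1 bond and the benzofuran intact. This is eased because the trans ring is the thermodynamic isomer, so reversible opening of C2–O1 returns the same compound.

**14 to 12 and 13.** The biaryl bond between C6 of ring A and C2 of the benzofuran is cut. The benzofuran is the most electrophile-sensitive part and is commercially available as 13, so it is kept out of the carbene step and the acid step. What remains, 12, is a plain aryl bromide. The forward demand is a cross-coupling of an electron-rich bromide with a 2-heteroarylboronic acid that loses boron easily, so a fast catalyst at mild temperature is needed.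

**12 to 11.** No skeletal bond is cut; only the configuration at C2 changes, by breaking and re-forming C2–O1. The insertion is expected to deliver the cis isomer, whereas the target is trans. This frees the key step from any demand on diastereoselectivity, since only the absolute configuration at C3 has to be right. The forward demand is reversible ionisation of C2–O1 without loss of the C3 proton. It is therefore placed at the bromide stage, before the benzofuran is present.

**11 to 10 to 9.** The C2–C3 bond is cut, leading to the diazo compound 10, which is traced to its N–N reduced form 9. Ring B and both stereocentres then come from an acyclic diaryl ketone derivative that has no stereocentre. The design of 10 is deliberate in three respects: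
- bromine rather than the benzofuran sits at the future C6, so no electron-rich heteroarene is offered to the carbene;
- the future C4 oxygen is a methyl ether, the smallest group with the least hydridic C–H bonds;
- 10 is made in the flask and never isolated.

The forward demand is catalyst control of C3 and site selectivity between the two ether groups that flank the carbene.

**9 to 8 to 7.** The C=N bond is traced to C=O, and C=O to the carbinol. The forward demand is a condensation at a carbonyl group flanked by two ortho substituents, which needs forcing conditions.

**7 to 4 and 5 (through 6).** The bond between the carbinol carbon (future C3) and the resorcinol ring is cut. This gives an aldehyde and an aryl halide of commercial type. The forward demand is that 6 adds to the aldehyde without exchanging with the aryl bromide of 4.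

**4 to 2 and 3, and 2 to 1.** The O–CH2 bond (future O1–C2) is cut, and one of the two equivalent methyl ethers of 1 is taken off. The 4-methoxybenzyl group serves both as the carrier of C2 with its aryl group and as the source of the hydridic C–H bond. The forward demand is clean mono-demethylation, which chelation to the aldehyde provides.

## Other disconnections considered

**Alternative 1:** The cut goes through ring A: C3a–C7a, C4–C5 and C7–C7a. C5, C6, C7 and C7a come from 3-(6-methoxy-1-benzofuran-2-yl)cyclobut-2-en-1-one A1. C3a and C4 come from the triisopropylsilyl ynol ether A2, which already holds the C3 methine and the silyl-protected C2 carbinol.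
- Forward key step: heating A1 with A2 would start the Danheiser benzannulation (four-electron ring opening to a vinylketene, regioselective [2+2] addition of the ynol ether, a second four-electron opening, six-electron closure, tautomerisation). It would give phenol A3, whose side chain is flanked by a free hydroxyl (future O1) and a silyl ether (future C4–OH). Ring B would be closed afterwards by forming O1–C2.
- In favour: the 1,2,3,5-pattern of ring A is fixed without ambiguity, the two ring A oxygens emerge differentiated, and the benzofuran arrives inside a fragment. The key step needs neither a metal nor a chiral catalyst. On regiocontrol of ring A and on the cost of the key step it is the equal or the better of the chosen plan.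
- Against: the pericyclic cascade creates no stereocentre. C3 must be set earlier in an acyclic precursor and carried, as a benzylic and propargylic methine, through the strongly basic ester-to-ynolate homologation that makes A2 and through a hot benzannulation. Racemisation and alkyne-to-allene isomerisation are real threats there. A1 itself needs several steps, and ring B still has to be closed.
- Comparison: structurally it builds an aromatic ring that the chosen plan buys as 1. Mechanistically it is robust but stereochemically silent, whereas the chosen plan makes the decisive centre in its key step. In step economy it is clearly longer.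

**Alternative 2:** Both heteroring bonds, C2–C3 and O1–C2, are cut. This leads to the ortho-quinone methide A5, released from sulfone A4 by loss of sulfinate, and to a one-carbon donor, the ylide of the chiral 4-methoxybenzyl thiolanium salt A6, used as the enantiomer that gives the (3S) series.
- Forward key step: Cs2CO3 would unmask A5 and deprotonate A6. The ylide carbon adds to the exocyclic carbon (C3) and the phenoxide displaces the sulfide, closing ring B to A7, which is the same compound as 14.
- In favour: one step makes two bonds, the ring and both stereocentres. The anti betaine leads to the trans isomer directly, so no epimerisation step is needed, and no hydrazine or diazo compound is handled. On step economy, on diastereocontrol and on reagent hazard this plan is better than the chosen one.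
- Against: the chiral information sits on the ylide carbon (C2), the centre that could be corrected anyway. C3 arises only indirectly, from face selection on a planar, crowded quinone methide of uncertain exocyclic geometry. Any cis by-product would end as the enantiomer after equilibration at C2. Asymmetric versions are far better founded for stabilised ylides than for a semi-stabilised benzyl ylide, which also tends to self-couple to a stilbene. A5 carries the electron-rich benzofuran.
- Comparison: structurally both plans close ring B at the same place. Mechanistically the chosen plan puts catalyst control on the non-correctable C3 and leaves C2 to thermodynamics, which is the safer distribution of control. In step count the alternative wins. For that reason it is kept as the fallback for the key step.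

**Alternative 3:** The resorcinol ring on C3 is cut through one ring bond, leading back to the diketo-dioxinone A8. Here C3 bears a 1,3-diketone chain that ends in a 2,2-dimethyl-1,3-dioxin-4-one.
- Forward key step: Et3N or Cs2CO3 would bring about aldol condensation of the dioxinone α-carbon with the acyl carbon on C3. Dehydration and enolisation would give the benzodioxinone A9. Cleavage of the dioxinone ring and decarboxylation would then have to follow before the last ethers are removed.
- In favour: the aromatisation is mild and biomimetic. C3 becomes a carbonyl-bearing centre, which opens access through well-developed donor–acceptor carbene or enolate chemistry. The two phenols of the new ring need no Lewis acid for their release, so only three ethers remain to be cleaved at the end. On the final deprotection it is better than the chosen plan.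
- Against: in A8 the C3–H bond is α to a ketone and benzylic, and O1 is β to it. Base can therefore epimerise C3 or expel the phenoxide and open ring B, which puts the non-correctable centre at risk in the key step itself. Building the chain adds several steps, and two more are spent deleting a carboxyl carbon that was introduced only to make the fold work.
- Comparison: structurally it constructs a ring that the chosen plan takes from commercial 5. Mechanistically it is elegant but places the fragile centre next to a carbonyl group, where the chosen plan creates it in a neutral, non-enolisable setting. In step economy it is longer.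

Key step: step 6

## Route

In step 6 the enantiomer of Rh2(PTAD)4, dirhodium tetrakis[(1-adamantyl)(N-phthalimido)acetate], that leads to the (3S) series with this di-ortho-substituted carbene is chosen by trial.

**Step 1**
Reactants: 1 4-bromo-2,6-dimethoxybenzaldehyde
Product: 2 4-bromo-2-hydroxy-6-methoxybenzaldehyde
Conditions: BCl3 (1.2 equiv), CH2Cl2, −78 to 0 °C; then H2O
Reagents that add atoms: none
Why: Chelation-directed Lewis-acid ether cleavage: BCl3 binds the aldehyde oxygen and one ortho methoxy oxygen, chloride removes that methyl group, and the resulting six-membered aryloxyboron chelate deactivates the second methoxy group, so only one ether should be cleaved.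

**Step 2**
Reactants: 2 4-bromo-2-hydroxy-6-methoxybenzaldehyde; 3 4-methoxybenzyl chloride
Product: 4 4-bromo-2-methoxy-6-[(4-methoxyphenyl)methoxy]benzaldehyde
Conditions: K2CO3, KI (cat.), DMF, 60 °C
Reagents that add atoms: none
Why: Williamson ether synthesis; the phenoxide of 2 is alkylated by the reactive benzylic chloride under iodide catalysis, and no other nucleophilic site is present.

**Step 3**
Reactants: 4 4-bromo-2-methoxy-6-[(4-methoxyphenyl)methoxy]benzaldehyde; 5 1-bromo-3,5-dimethoxybenzene
Product: 7 racemic [4-bromo-2-methoxy-6-[(4-methoxyphenyl)methoxy]phenyl](3,5-dimethoxyphenyl)methanol, via (3,5-dimethoxyphenyl)magnesium bromide 6 (not isolated)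
Conditions: 5 (1.4 equiv), Mg, I2 (cat.), THF, 50 °C; then 4, THF, −40 to 0 °C; then aq NH4Cl
Reagents that add atoms: none
Why: Grignard addition; 6 adds to the aldehyde much faster than it exchanges with the aryl bromide of 4 at low temperature. The new carbinol centre is racemic and is erased in step 4.

**Step 4**
Reactants: 7 racemic [4-bromo-2-methoxy-6-[(4-methoxyphenyl)methoxy]phenyl](3,5-dimethoxyphenyl)methanol
Product: 8 [4-bromo-2-methoxy-6-[(4-methoxyphenyl)methoxy]phenyl](3,5-dimethoxyphenyl)methanone
Conditions: Dess–Martin periodinane (1.3 equiv), CH2Cl2, rt
Reagents that add atoms: none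
Why: Dess–Martin oxidation of a secondary diaryl carbinol; the nearly neutral conditions spare the 4-methoxybenzyl ether and the aryl bromide, and the hypervalent iodine reagent is not slowed by the two ortho substituents.

**Step 5**
Reactants: 8 [4-bromo-2-methoxy-6-[(4-methoxyphenyl)methoxy]phenyl](3,5-dimethoxyphenyl)methanone
Product: 9 [4-bromo-2-methoxy-6-[(4-methoxyphenyl)methoxy]phenyl](3,5-dimethoxyphenyl)methanone hydrazone (E/Z mixture)
Conditions: N2H4·H2O (20 equiv), AcOH (cat.), EtOH, 100 °C, sealed tube
Reagents that add atoms: hydrazine (used as its hydrate), NN
Why: Acid-catalysed hydrazone condensation; heat and a large excess of hydrazine are used because the carbonyl group is flanked by two ortho substituents, and the excess suppresses azine formation. The C=N geometry is irrelevant because both isomers give the same diazo compound.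

**Step 6**
Reactants: 9 [4-bromo-2-methoxy-6-[(4-methoxyphenyl)methoxy]phenyl](3,5-dimethoxyphenyl)methanone hydrazone
Product: 11 (2R,3S)-6-bromo-3-(3,5-dimethoxyphenyl)-4-methoxy-2-(4-methoxyphenyl)-2,3-dihydro-1-benzofuran (cis), via diaryldiazomethane 10 (not isolated)
Conditions: MnO2 (8 equiv), CH2Cl2, 0 °C; then Rh2(PTAD)4 (1 mol %, enantiomer giving the (3S) product), high dilution, 0 °C to rt
Reagents that add atoms: none
Why: MnO2 dehydrogenates 9 to the diaryldiazomethane 10, and the dirhodium tetracarboxylate then expels N2 from 10 to give a rhodium-bound diaryl carbene whose two aryl donors make it selective enough to leave the arene rings alone. The carbene carbon (future C3) takes a hydrogen from the O–CH2 group 1,5 to it in an asynchronous, hydride-transfer-like event, and the C2–C3 bond forms as the oxocarbenium and rhodium-bound benzhydryl pair collapses; the closest known reaction is the enantioselective intramolecular C–H insertion of donor–donor carbenes into benzyl ethers, which gives cis-2,3-diaryl-2,3-dihydrobenzofurans. Ring B is closed as a five-membered ring by 1,5-insertion, which in the stepwise limit is a 5-endo-trig attack of the rhodium-bearing carbon on the aryl-stabilised oxocarbenium ion. C3 is set by the catalyst: the chiral pocket of the four adamantyl(phthalimido)acetate ligands decides which face of the carbene receives hydrogen and carbon. C2 is set relative to C3 by the compact closing geometry, which should place the two aryl groups cis; this centre is provisional because step 7 equilibrates it. Site selectivity is needed between the 4-methoxybenzyl C–H bonds and the C–H bonds of the C4 methoxy group, both 1,5 to the carbene; the benzylic, oxygen-flanked and para-methoxy-activated bonds are far more hydridic, so insertion there should dominate. Azine formation and O–H insertion are held back by generating 10 cold, at high dilution and only in the amount that the catalyst consumes.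

**Step 7**
Reactants: 11 (2R,3S)-6-bromo-3-(3,5-dimethoxyphenyl)-4-methoxy-2-(4-methoxyphenyl)-2,3-dihydro-1-benzofuran
Product: 12 (2S,3S)-6-bromo-3-(3,5-dimethoxyphenyl)-4-methoxy-2-(4-methoxyphenyl)-2,3-dihydro-1-benzofuran (trans)
Conditions: CF3CO2H/CH2Cl2 (1:10), 0 °C to rt
Reagents that add atoms: none
Why: Acid-promoted epimerisation of a 2-aryl-2,3-dihydrobenzofuran: protonation of O1 ionises the C2–O1 bond to a 4-methoxybenzylic cation, which the liberated phenol recaptures (5-exo), and repeated opening and closing should drain the cis isomer into the less strained trans isomer, giving C2 the S configuration. C3 is not part of the ionising bond and should keep the configuration set in step 6; no benzofuran is yet present to intercept the cation.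

**Step 8**
Reactants: 12 (2S,3S)-6-bromo-3-(3,5-dimethoxyphenyl)-4-methoxy-2-(4-methoxyphenyl)-2,3-dihydro-1-benzofuran; 13 (6-methoxy-1-benzofuran-2-yl)boronic acid
Product: 14 (2S,3S)-3-(3,5-dimethoxyphenyl)-4-methoxy-6-(6-methoxy-1-benzofuran-2-yl)-2-(4-methoxyphenyl)-2,3-dihydro-1-benzofuran
Conditions: 13 (1.5 equiv), Pd(OAc)2 (5 mol %), SPhos (10 mol %), K3PO4, THF/H2O, 50 °C
Reagents that add atoms: none
Why: Suzuki–Miyaura coupling; the bulky, electron-rich biarylphosphine lets the electron-rich aryl bromide couple at mild temperature, fast enough to outrun protodeboronation of the 2-benzofuranylboronic acid. The medium is basic and the stereocentres are remote from the reacting carbon, so the C2–O1 bond is not ionised.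

**Step 9**
Reactants: 14 (2S,3S)-3-(3,5-dimethoxyphenyl)-4-methoxy-6-(6-methoxy-1-benzofuran-2-yl)-2-(4-methoxyphenyl)-2,3-dihydro-1-benzofuran
Product: 15 5-[(2S,3S)-4-hydroxy-6-(6-hydroxy-1-benzofuran-2-yl)-2-(4-hydroxyphenyl)-2,3-dihydro-1-benzofuran-3-yl]benzene-1,3-diol (CNP0112262.1)
Conditions: BBr3 (12 equiv), CH2Cl2, −78 °C to rt, argon, dark; then H2O, 0 °C
Reagents that add atoms: none
Why: Lewis-acid cleavage of aryl methyl ethers with BBr3 (bromide attacks the methyl carbon of each boron-complexed ether), the standard last step for permethylated polyphenols of this family. The trans ring is the thermodynamic isomer and ring A becomes symmetrical about the C3a–C6 axis once the C4 ether is cleaved, so any reversible opening of C2–O1 should close again to the same compound.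

## Compound list

1 | 4-bromo-2,6-dimethoxybenzaldehyde | COc1cc(Br)cc(OC)c1C=O | starting material
2 | 4-bromo-2-hydroxy-6-methoxybenzaldehyde | COc1cc(Br)cc(O)c1C=O | intermediate
3 | 4-methoxybenzyl chloride | COc1ccc(CCl)cc1 | starting material
4 | 4-bromo-2-methoxy-6-[(4-methoxyphenyl)methoxy]benzaldehyde | COc1ccc(COc2cc(Br)cc(OC)c2C=O)cc1 | intermediate
5 | 1-bromo-3,5-dimethoxybenzene | COc1cc(Br)cc(OC)c1 | starting material
6 | (3,5-dimethoxyphenyl)magnesium bromide | COc1cc(OC)cc([Mg]Br)c1 | intermediate (not isolated)
7 | racemic [4-bromo-2-methoxy-6-[(4-methoxyphenyl)methoxy]phenyl](3,5-dimethoxyphenyl)methanol | COc1ccc(COc2cc(Br)cc(OC)c2C(O)c2cc(OC)cc(OC)c2)cc1 | intermediate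
8 | [4-bromo-2-methoxy-6-[(4-methoxyphenyl)methoxy]phenyl](3,5-dimethoxyphenyl)methanone | COc1ccc(COc2cc(Br)cc(OC)c2C(=O)c2cc(OC)cc(OC)c2)cc1 | intermediate
9 | hydrazone of 8 (E/Z mixture) | COc1ccc(COc2cc(Br)cc(OC)c2C(=NN)c2cc(OC)cc(OC)c2)cc1 | intermediate
10 | 5-bromo-2-[diazo(3,5-dimethoxyphenyl)methyl]-1-methoxy-3-[(4-methoxyphenyl)methoxy]benzene | [N-]=[N+]=C(c1cc(OC)cc(OC)c1)c1c(OC)cc(Br)cc1OCc1ccc(OC)cc1 | intermediate (not isolated)
11 | (2R,3S)-6-bromo-3-(3,5-dimethoxyphenyl)-4-methoxy-2-(4-methoxyphenyl)-2,3-dihydro-1-benzofuran (cis) | COc1ccc([C@@H]2Oc3cc(Br)cc(OC)c3[C@@H]2c2cc(OC)cc(OC)c2)cc1 | intermediate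
12 | (2S,3S)-6-bromo-3-(3,5-dimethoxyphenyl)-4-methoxy-2-(4-methoxyphenyl)-2,3-dihydro-1-benzofuran (trans) | COc1ccc([C@H]2Oc3cc(Br)cc(OC)c3[C@@H]2c2cc(OC)cc(OC)c2)cc1 | intermediate
13 | (6-methoxy-1-benzofuran-2-yl)boronic acid | COc1ccc2cc(B(O)O)oc2c1 | starting material
14 | (2S,3S)-3-(3,5-dimethoxyphenyl)-4-methoxy-6-(6-methoxy-1-benzofuran-2-yl)-2-(4-methoxyphenyl)-2,3-dihydro-1-benzofuran | COc1ccc([C@H]2Oc3cc(-c4cc5ccc(OC)cc5o4)cc(OC)c3[C@@H]2c2cc(OC)cc(OC)c2)cc1 | intermediate
15 | 5-[(2S,3S)-4-hydroxy-6-(6-hydroxy-1-benzofuran-2-yl)-2-(4-hydroxyphenyl)-2,3-dihydro-1-benzofuran-3-yl]benzene-1,3-diol | Oc1ccc([C@H]2Oc3cc(-c4cc5ccc(O)cc5o4)cc(O)c3[C@@H]2c2cc(O)cc(O)c2)cc1 | target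

## Step count and least certain steps

Total: 9 steps. Longest linear sequence: 9 steps (1 to 15); 3, 5 and 13 enter as commercial reagents.

**Step 6 (key step).** The most likely failure is erosion of enantioselectivity. The carbene-bearing ring has two ortho substituents and is twisted out of conjugation, which changes how the substrate sits in the catalyst pocket. Further losses can come from azine formation and from insertion into the C4 methoxy group.
- Fallback, from 2 and 6 to 12 (step 7 is then not needed): an excess of 6 is added to 2, one equivalent being spent on the phenol, to give 5-bromo-2-[(3,5-dimethoxyphenyl)(hydroxy)methyl]-3-methoxyphenol F1.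
- Sodium 4-methylbenzenesulfinate in aqueous formic acid exchanges the benzylic hydroxyl for a sulfonyl group to give 5-bromo-2-[(3,5-dimethoxyphenyl)(4-methylbenzenesulfonyl)methyl]-3-methoxyphenol F2.
- Cs2CO3 in CH2Cl2 eliminates sulfinate to the ortho-quinone methide 3-bromo-6-[(3,5-dimethoxyphenyl)methylidene]-5-methoxycyclohexa-2,4-dien-1-one F3.
- F3 is trapped in the same flask by the ylide generated from trans-1-[(4-methoxyphenyl)methyl]-2,5-dimethylthiolan-1-ium tetrafluoroborate F4, itself prepared from trans-2,5-dimethylthiolane, 3 and AgBF4.
- Conjugate addition at the exocyclic carbon and displacement of the sulfide by the phenoxide should give the trans ring directly, that is 12. The thiolane enantiomer would be chosen to match the (3S) series.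

**Step 5.** The most likely failure is slow and incomplete condensation at a carbonyl group shielded by two ortho substituents, with decomposition when the conditions are forced.
- Fallback, from 8 to 9: 8 is treated with 1,2-bis(tert-butyldimethylsilyl)hydrazine and catalytic Sc(OTf)3. This is a silyl-transfer condensation driven by loss of silanol and is known to work with hindered ketones. It gives the N-(tert-butyldimethylsilyl)hydrazone F5.
- n-Bu4NF in THF removes the silyl group and returns 9.

**Step 7.** The most likely failure is loss of the C3 proton from the ring-opened cation. Re-protonation of the resulting triarylethene would erode the configuration at C3. Intermolecular capture of the cation by a dimethoxyphenyl ring is a second loss.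
- Fallback, from 11 to 15: 11 is coupled with 13 under the conditions of step 8 to give the cis pentamethyl ether (2R,3S)-3-(3,5-dimethoxyphenyl)-4-methoxy-6-(6-methoxy-1-benzofuran-2-yl)-2-(4-methoxyphenyl)-2,3-dihydro-1-benzofuran F6.
- The BBr3 treatment of step 9 is applied to F6. Once the para oxygen of the C2 aryl group is free, C2–O1 can open through a para-quinone methide and close again without strong Brønsted acid. Equilibration to trans is therefore expected during ether cleavage and work-up, and 15 is reached without a separate acid step.

**Step 8.** The most likely failure is protodeboronation of 13 before transmetalation, because 2-benzofuranylboronic acids lose boron readily in aqueous base.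
- Fallback, from 12 to 14: direct C–H arylation of commercial 6-methoxy-1-benzofuran at C2 with 12 (Pd(OAc)2, tricyclohexylphosphonium tetrafluoroborate, pivalic acid, K2CO3, N,N-dimethylacetamide, 100 °C). This is a concerted metalation–deprotonation coupling that needs no boron reagent and makes no new intermediate.

**Step 9.** The most likely failure is incomplete cleavage of the hindered C4 ether together with electrophilic degradation of the electron-rich benzofuran and of the ionisable C2 centre during the long exposure that five ethers need.
- Fallback, from 12 to 15: BBr3 is applied to 12, which has only four ethers and no benzofuran, to give 5-[(2S,3S)-6-bromo-4-hydroxy-2-(4-hydroxyphenyl)-2,3-dihydro-1-benzofuran-3-yl]benzene-1,3-diol F7.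
- Commercial 1-benzofuran-6-ol is borylated at C2 with pinacolborane, [Ir(OMe)(cod)]2 and 4,4'-di-tert-butyl-2,2'-bipyridine (the phenol is masked in the flask as its borate) to give 2-(4,4,5,5-tetramethyl-1,3,2-dioxaborolan-2-yl)-1-benzofuran-6-ol F8.
- Suzuki–Miyaura coupling of F7 with F8 (Pd(OAc)2, SPhos, K3PO4, degassed THF/H2O) gives 15 directly, so the last step is a mild cross-coupling and not a Lewis-acid treatment.

## Further compounds

F1 | step 6 | racemic 5-bromo-2-[(3,5-dimethoxyphenyl)(hydroxy)methyl]-3-methoxyphenol | COc1cc(OC)cc(C(O)c2c(O)cc(Br)cc2OC)c1
F2 | step 6 | racemic 5-bromo-2-[(3,5-dimethoxyphenyl)(4-methylbenzenesulfonyl)methyl]-3-methoxyphenol | COc1cc(OC)cc(C(c2c(O)cc(Br)cc2OC)S(=O)(=O)c2ccc(C)cc2)c1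
F3 | step 6 | 3-bromo-6-[(3,5-dimethoxyphenyl)methylidene]-5-methoxycyclohexa-2,4-dien-1-one | COC1=CC(Br)=CC(=O)C1=Cc1cc(OC)cc(OC)c1
F4 | step 6 | trans-1-[(4-methoxyphenyl)methyl]-2,5-dimethylthiolan-1-ium tetrafluoroborate (one enantiomer; thiolane stereochemistry not shown here or in A6) | CC1CCC(C)[S+]1Cc1ccc(OC)cc1.F[B-](F)(F)F
F5 | step 5 | N-(tert-butyldimethylsilyl)hydrazone of 8 | COc1ccc(COc2cc(Br)cc(OC)c2C(=NN[Si](C)(C)C(C)(C)C)c2cc(OC)cc(OC)c2)cc1
F6 | step 7 | (2R,3S)-3-(3,5-dimethoxyphenyl)-4-methoxy-6-(6-methoxy-1-benzofuran-2-yl)-2-(4-methoxyphenyl)-2,3-dihydro-1-benzofuran (cis) | COc1ccc([C@@H]2Oc3cc(-c4cc5ccc(OC)cc5o4)cc(OC)c3[C@@H]2c2cc(OC)cc(OC)c2)cc1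
F0 | step 8 | none | none
F7 | step 9 | 5-[(2S,3S)-6-bromo-4-hydroxy-2-(4-hydroxyphenyl)-2,3-dihydro-1-benzofuran-3-yl]benzene-1,3-diol | Oc1ccc([C@H]2Oc3cc(Br)cc(O)c3[C@@H]2c2cc(O)cc(O)c2)cc1
F8 | step 9 | 2-(4,4,5,5-tetramethyl-1,3,2-dioxaborolan-2-yl)-1-benzofuran-6-ol | CC1(C)OB(c2cc3ccc(O)cc3o2)OC1(C)C
A1 | alternative 1 | 3-(6-methoxy-1-benzofuran-2-yl)cyclobut-2-en-1-one | COc1ccc2cc(C3=CC(=O)C3)oc2c1
A2 | alternative 1 | tert-butyl{[(1S,2S)-2-(3,5-dimethoxyphenyl)-1-(4-methoxyphenyl)-4-[(triisopropylsilyl)oxy]but-3-yn-1-yl]oxy}dimethylsilane | CC(C)[Si](C(C)C)(C(C)C)OC#C[C@@H]([C@H](O[Si](C)(C)C(C)(C)C)c1ccc(OC)cc1)c1cc(OC)cc(OC)c1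
A3 | alternative 1 | 2-[(1S,2S)-2-[(tert-butyldimethylsilyl)oxy]-1-(3,5-dimethoxyphenyl)-2-(4-methoxyphenyl)ethyl]-5-(6-methoxy-1-benzofuran-2-yl)-3-[(triisopropylsilyl)oxy]phenol | CC(C)[Si](C(C)C)(C(C)C)Oc1cc(-c2cc3ccc(OC)cc3o2)cc(O)c1[C@@H]([C@H](O[Si](C)(C)C(C)(C)C)c1ccc(OC)cc1)c1cc(OC)cc(OC)c1
A4 | alternative 2 | racemic 2-[(3,5-dimethoxyphenyl)(4-methylbenzenesulfonyl)methyl]-3-methoxy-5-(6-methoxy-1-benzofuran-2-yl)phenol | COc1ccc2cc(-c3cc(O)c(C(c4cc(OC)cc(OC)c4)S(=O)(=O)c4ccc(C)cc4)c(OC)c3)oc2c1
A5 | alternative 2 | 6-[(3,5-dimethoxyphenyl)methylidene]-5-methoxy-3-(6-methoxy-1-benzofuran-2-yl)cyclohexa-2,4-dien-1-one | COc1ccc2cc(C3=CC(=O)C(=Cc4cc(OC)cc(OC)c4)C(OC)=C3)oc2c1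
A6 | alternative 2 | trans-1-[(4-methoxyphenyl)methyl]-2,5-dimethylthiolan-1-ium tetrafluoroborate | CC1CCC(C)[S+]1Cc1ccc(OC)cc1.F[B-](F)(F)F
A7 | alternative 2 | (2S,3S)-3-(3,5-dimethoxyphenyl)-4-methoxy-6-(6-methoxy-1-benzofuran-2-yl)-2-(4-methoxyphenyl)-2,3-dihydro-1-benzofuran | COc1ccc([C@H]2Oc3cc(-c4cc5ccc(OC)cc5o4)cc(OC)c3[C@@H]2c2cc(OC)cc(OC)c2)cc1
A8 | alternative 3 | 6-{4-[(2S,3S)-4-methoxy-6-(6-methoxy-1-benzofuran-2-yl)-2-(4-methoxyphenyl)-2,3-dihydro-1-benzofuran-3-yl]-2,4-dioxobutyl}-2,2-dimethyl-4H-1,3-dioxin-4-one | COc1ccc([C@H]2Oc3cc(-c4cc5ccc(OC)cc5o4)cc(OC)c3[C@@H]2C(=O)CC(=O)CC2=CC(=O)OC(C)(C)O2)cc1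
A9 | alternative 3 | 7-hydroxy-5-[(2S,3S)-4-methoxy-6-(6-methoxy-1-benzofuran-2-yl)-2-(4-methoxyphenyl)-2,3-dihydro-1-benzofuran-3-yl]-2,2-dimethyl-4H-1,3-benzodioxin-4-one | COc1ccc([C@H]2Oc3cc(-c4cc5ccc(OC)cc5o4)cc(OC)c3[C@@H]2c2cc(O)cc3OC(C)(C)OC(=O)c23)cc1
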